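**Plan**

Ring A is numbered C1 (carries the 2-(3-methoxyphenyl)ethyl chain), C2, C4, C6 (4-hydroxybenzyl), C3 (OH), C5 (OMe); open-chain precursors keep these numbers.
Retrosynthesis: after removal of the protecting groups and the C5 O-methyl, the C1–C6 bond of ring A is cut. C1 and C6 each carry a CH2 substituent, so this bond can be the ring alkene made from two 1,1-disubstituted alkenes, with the C5 oxygen next to C6 as a ketone and the hydrogen on C2 letting the dienone become the phenol.
The resulting 1,4,7-trien-3-one is cut at C5–C6 (vinyllithium plus N-methoxy-N-methylamide), at the O–CH2 bond of the C3 enol ether, at C3–C4 (Claisen-type acylation), at C2–CH2Ar (dienediolate alkylation) and at C1–CH2 of the phenethyl chain (Grignard opening of diketene).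
Forward: the C1–C3 acid and the C4–C5 amide are joined, the C3 oxygen is fixed as an E enol ether, the C6 alkene is added, and ring A (the only ring made; the other four benzene rings are bought) closes by metathesis. O-methylation and hydrogenolysis finish the synthesis.
Stereochemistry: the target is achiral; the only stereochemical demand is the E enol ether (C2 and C5 cis), set in the O-alkylation, and the sp3 centres at C2 and C4 are transient and uncontrolled.

Key step: step 9

Remark: ring A is symmetric apart from the O-methyl group (C2 and C6 carry the same substituent), so the protected and the free oxygen of the ring-closure product need not be told apart by position; solutions of LiN(i-Pr)2, KN(SiMe3)2, t-BuLi and i-PrMgCl are taken as purchased.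

**Route**

Step 1
Reactants: 1 1-(2-bromoethyl)-3-methoxybenzene; 2 diketene
Product: 4 5-(3-methoxyphenyl)-3-methylidenepentanoic acid, via 2-(3-methoxyphenyl)ethylmagnesium bromide 3 (not isolated)
Conditions: Mg, THF, rt; then 2, CoI2 (5 mol%), THF, −78 → 0 °C; aq. HCl
Reagents that add atoms: none
Why: Cobalt-catalysed coupling of a Grignard reagent with diketene cleaves the vinylic C–O bond of the β-lactone and is a known one-step entry to 3-methylidenealkanoic acids, so the 1,1-disubstituted C1 alkene is in place without any carbonyl methylenation.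

Step 2
Reactants: 4 5-(3-methoxyphenyl)-3-methylidenepentanoic acid; 5 4-(benzyloxy)benzyl chloride
Product: 7 rac-2-[4-(benzyloxy)benzyl]-5-(3-methoxyphenyl)-3-methylidenepentanoic acid, via dilithium dienediolate 6 (not isolated)
Conditions: LiN(i-Pr)2 (2.2 equiv), THF, −78 → 0 °C; then 5, −78 °C → rt; aq. HCl
Reagents that add atoms: none
Why: Alkylation of the lithium dienediolate of a but-3-enoic acid with a benzylic halide should take place mainly at the α-carbon under kinetic control and leave the alkene unconjugated, which puts the benzyl group on C2; the new stereocentre is racemic and disappears when ring A becomes aromatic.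

Step 3
Reactants: 8 methyl 3-(4-hydroxyphenyl)propanoate
Product: 9 methyl 3-[4-(benzyloxy)phenyl]propanoate
Conditions: BnBr, K2CO3, acetone, reflux
Reagents that add atoms: benzyl bromide, BrCc1ccccc1
Why: Williamson ether synthesis masks the phenol before any enolate chemistry.

Step 4
Reactants: 9 methyl 3-[4-(benzyloxy)phenyl]propanoate
Product: 10 3-[4-(benzyloxy)phenyl]-N-methoxy-N-methylpropanamide
Conditions: MeNH(OMe)·HCl, i-PrMgCl, THF, −20 → 0 °C; aq. NH4Cl
Reagents that add atoms: N,O-dimethylhydroxylamine hydrochloride, CNOC.Cl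
Why: Aminolysis of the methyl ester by the chloromagnesium amide of N,O-dimethylhydroxylamine is the standard ester-to-Weinreb-amide conversion and provides the acyl group that later stops at the ketone stage.

Step 5
Reactants: 7 rac-2-[4-(benzyloxy)benzyl]-5-(3-methoxyphenyl)-3-methylidenepentanoic acid; 10 3-[4-(benzyloxy)phenyl]-N-methoxy-N-methylpropanamide
Product: 13 2,4-bis[4-(benzyloxy)benzyl]-N-methoxy-7-(3-methoxyphenyl)-N-methyl-5-methylidene-3-oxoheptanamide (mixture of diastereomers), via acid chloride 11 (not isolated), via lithium amide enolate 12 (not isolated)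
Conditions: 7, (COCl)2, DMF (cat.), CH2Cl2, 0 °C → rt, evaporate; 10 (2.1 equiv), LiN(i-Pr)2 (2.1 equiv), THF, −78 °C; add 11 in THF at −78 °C; aq. NH4Cl at −78 °C
Reagents that add atoms: none
Why: Crossed Claisen-type C-acylation of a preformed lithium amide enolate by an acid chloride at low temperature forms the C3–C4 bond, and the second equivalent of enolate converts the β-keto amide into its own enolate, which shields the C2–H and the C1 alkene from base; the stereocentres at C2 and C4 form without control and are both lost later.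

Step 6
Reactants: 13 2,4-bis[4-(benzyloxy)benzyl]-N-methoxy-7-(3-methoxyphenyl)-N-methyl-5-methylidene-3-oxoheptanamide
Product: 15 rac-(2E)-2,4-bis[4-(benzyloxy)benzyl]-3-[(benzyloxy)methoxy]-N-methoxy-7-(3-methoxyphenyl)-N-methyl-5-methylidenehept-2-enamide, via potassium enolate 14 (not isolated)
Conditions: KN(SiMe3)2 (1.0 equiv), 18-crown-6, THF, −78 °C; then BnOCH2Cl, −78 → −20 °C
Reagents that add atoms: benzyl chloromethyl ether, ClCOCc1ccccc1
Why: O-alkylation of a β-dicarbonyl enolate by a hard alkoxymethyl chloride fixes the C3 oxygen as an enol ether at the only ketone present, and with the potassium ion held by the crown ether the enolate cannot chelate and should react in the arrangement with the ketone oxygen trans to the amide carbonyl, giving the E isomer in which C2 and C5 are cis.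

Step 7
Reactants: 16 1-(benzyloxy)-4-bromobenzene; 17 2,3-dibromoprop-1-ene
Product: 19 1-(benzyloxy)-4-(2-bromoprop-2-en-1-yl)benzene, via 4-(benzyloxy)phenylmagnesium bromide 18 (not isolated)
Conditions: Mg, THF, reflux; then 17, CuI (5 mol%), THF, 0 °C → rt
Reagents that add atoms: none
Why: Copper-catalysed substitution of the allylic bromide of 2,3-dibromopropene by an aryl Grignard reagent is a standard route to 2-bromo-3-arylpropenes, the vinylic bromide being inert.

Step 8
Reactants: 15 rac-(2E)-2,4-bis[4-(benzyloxy)benzyl]-3-[(benzyloxy)methoxy]-N-methoxy-7-(3-methoxyphenyl)-N-methyl-5-methylidenehept-2-enamide; 19 1-(benzyloxy)-4-(2-bromoprop-2-en-1-yl)benzene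
Product: 22 rac-(4E)-2,4,6-tris[4-(benzyloxy)benzyl]-5-[(benzyloxy)methoxy]-7-[2-(3-methoxyphenyl)ethyl]octa-1,4,7-trien-3-one, via vinyllithium 20 (not isolated), via tetrahedral lithium alkoxide 21 (not isolated)
Conditions: 19, t-BuLi (2 equiv), Et2O, −78 °C; then 15 in THF, −78 → −40 °C; cold aq. NH4Cl
Reagents that add atoms: none
Why: Bromine–lithium exchange followed by the Weinreb ketone synthesis forms the C5–C6 bond, the vinyllithium adding only once because the chelated adduct 21 persists until the cold quench, so the α-methylene ketone results without over-addition and without change of the enol ether geometry.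

Step 9
Reactants: 22 rac-(4E)-2,4,6-tris[4-(benzyloxy)benzyl]-5-[(benzyloxy)methoxy]-7-[2-(3-methoxyphenyl)ethyl]octa-1,4,7-trien-3-one
Product: 24 2,4,6-tris[4-(benzyloxy)benzyl]-3-[(benzyloxy)methoxy]-5-[2-(3-methoxyphenyl)ethyl]phenol, via cyclohexa-2,5-dienone 23 (not isolated)
Conditions: second-generation Hoveyda–Grubbs-type catalyst RuCl2(=CH-C6H4-2-O-i-Pr)(L), L = 1,3-bis(2-methylphenyl)imidazolidin-2-ylidene (10 mol%, in portions), 1,4-benzoquinone (20 mol%), toluene (0.005 M), 90 °C, argon sparge
Reagents that add atoms: none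
Why: The ruthenium alkylidene loads onto the unconjugated C1 methylene, adds across the C6 methylene of the α-methylene ketone to a ruthenacyclobutane and, on cycloreversion, closes the C1=C6 bond of cyclohexa-2,5-dienone 23 with loss of ethene, after which the hydrogen on C2 moves to oxygen by enolisation and phenol 24 forms irreversibly. The closest known reaction type is the ring-closing metathesis of 1,4,7-trien-3-ones with tautomerisation to phenols, combined with the ring-closing metathesis of two 1,1-disubstituted alkenes to a tetrasubstituted cycloalkene, for which the small N-(2-methylphenyl) groups of the carbene ligand open space at ruthenium. Ring A closes as a six-membered carbocycle by alkene–alkene metathesis in which C1 and C6 join and both terminal CH2 groups leave. No stereocentre is formed, and the racemic centre at C2 is erased by aromatisation. The step needs ring closure to win over dimerisation, over migration of the C1 alkene into conjugation by ruthenium hydrides and over acid-induced Nazarov closure of the cross-conjugated dienone; the E enol ether holds C2 and C5 cis so that the two methylenes lie within reach, the tetrasubstituted enol ether alkene is inert to the catalyst, and high dilution, benzoquinone and the neutral medium guard against the side reactions.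

Step 10
Reactants: 24 2,4,6-tris[4-(benzyloxy)benzyl]-3-[(benzyloxy)methoxy]-5-[2-(3-methoxyphenyl)ethyl]phenol
Product: 25 1-[(benzyloxy)methoxy]-2,4,6-tris[4-(benzyloxy)benzyl]-3-methoxy-5-[2-(3-methoxyphenyl)ethyl]benzene
Conditions: MeI, K2CO3, DMF, rt
Reagents that add atoms: iodomethane, CI
Why: Williamson O-methylation of the only free hydroxyl (on C5) proceeds under mild carbonate conditions that leave the benzyl and benzyloxymethyl ethers intact.

Step 11
Reactants: 25 1-[(benzyloxy)methoxy]-2,4,6-tris[4-(benzyloxy)benzyl]-3-methoxy-5-[2-(3-methoxyphenyl)ethyl]benzene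
Product: 26 2,4,6-tris(4-hydroxybenzyl)-3-methoxy-5-[2-(3-methoxyphenyl)ethyl]phenol (CNP0285788.0)
Conditions: H2 (1 atm), Pd/C (10%), EtOAc–MeOH, rt
Reagents that add atoms: none
Why: Catalytic hydrogenolysis cleaves the three aryl benzyl ethers and the benzyloxymethyl ether (lost as toluene and formaldehyde) in one operation, while the aryl methyl ethers and the diarylmethane and bibenzyl C–C bonds are inert.

**Compound list**

1 | 1-(2-bromoethyl)-3-methoxybenzene | COc1cccc(CCBr)c1 | starting material
2 | diketene (4-methylideneoxetan-2-one) | C=C1CC(=O)O1 | starting material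
3 | 2-(3-methoxyphenyl)ethylmagnesium bromide | COc1cccc(CC[Mg]Br)c1 | intermediate
4 | 5-(3-methoxyphenyl)-3-methylidenepentanoic acid | COc1cccc(CCC(=C)CC(=O)O)c1 | intermediate
5 | 4-(benzyloxy)benzyl chloride | ClCc1ccc(OCc2ccccc2)cc1 | starting material
6 | dilithium 5-(3-methoxyphenyl)-3-methylidenepent-1-ene-1,1-diolate (dienediolate of 4) | [Li]OC(O[Li])=CC(=C)CCc1cccc(OC)c1 | intermediate
7 | rac-2-[4-(benzyloxy)benzyl]-5-(3-methoxyphenyl)-3-methylidenepentanoic acid | COc1cccc(CCC(=C)C(Cc2ccc(OCc3ccccc3)cc2)C(=O)O)c1 | intermediate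
8 | methyl 3-(4-hydroxyphenyl)propanoate | COC(=O)CCc1ccc(O)cc1 | starting material
9 | methyl 3-[4-(benzyloxy)phenyl]propanoate | COC(=O)CCc1ccc(OCc2ccccc2)cc1 | intermediate
10 | 3-[4-(benzyloxy)phenyl]-N-methoxy-N-methylpropanamide | CON(C)C(=O)CCc1ccc(OCc2ccccc2)cc1 | intermediate
11 | rac-2-[4-(benzyloxy)benzyl]-5-(3-methoxyphenyl)-3-methylidenepentanoyl chloride | COc1cccc(CCC(=C)C(Cc2ccc(OCc3ccccc3)cc2)C(Cl)=O)c1 | intermediate
12 | lithium 3-[4-(benzyloxy)phenyl]-1-[methoxy(methyl)amino]prop-1-en-1-olate (enolate of 10) | CON(C)C(O[Li])=CCc1ccc(OCc2ccccc2)cc1 | intermediate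
13 | 2,4-bis[4-(benzyloxy)benzyl]-N-methoxy-7-(3-methoxyphenyl)-N-methyl-5-methylidene-3-oxoheptanamide (mixture of diastereomers) | CON(C)C(=O)C(Cc1ccc(OCc2ccccc2)cc1)C(=O)C(Cc1ccc(OCc2ccccc2)cc1)C(=C)CCc1cccc(OC)c1 | intermediate
14 | potassium enolate of 13 (enolised between C3 and C4, geometry not fixed) | CON(C)C(=O)C(Cc1ccc(OCc2ccccc2)cc1)=C(O[K])C(Cc1ccc(OCc2ccccc2)cc1)C(=C)CCc1cccc(OC)c1 | intermediate
15 | rac-(2E)-2,4-bis[4-(benzyloxy)benzyl]-3-[(benzyloxy)methoxy]-N-methoxy-7-(3-methoxyphenyl)-N-methyl-5-methylidenehept-2-enamide | CON(C)C(=O)/C(Cc1ccc(OCc2ccccc2)cc1)=C(/OCOCc1ccccc1)C(Cc1ccc(OCc2ccccc2)cc1)C(=C)CCc1cccc(OC)c1 | intermediate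
16 | 1-(benzyloxy)-4-bromobenzene | Brc1ccc(OCc2ccccc2)cc1 | starting material
17 | 2,3-dibromoprop-1-ene | C=C(Br)CBr | starting material
18 | 4-(benzyloxy)phenylmagnesium bromide | Br[Mg]c1ccc(OCc2ccccc2)cc1 | intermediate
19 | 1-(benzyloxy)-4-(2-bromoprop-2-en-1-yl)benzene | C=C(Br)Cc1ccc(OCc2ccccc2)cc1 | intermediate
20 | 3-[4-(benzyloxy)phenyl]prop-1-en-2-yllithium | [Li]C(=C)Cc1ccc(OCc2ccccc2)cc1 | intermediate
21 | lithium alkoxide of the tetrahedral adduct of 20 to the amide carbonyl of 15 | [Li]OC(N(C)OC)(C(=C)Cc1ccc(OCc2ccccc2)cc1)/C(Cc1ccc(OCc2ccccc2)cc1)=C(/OCOCc1ccccc1)C(Cc1ccc(OCc2ccccc2)cc1)C(=C)CCc1cccc(OC)c1 | intermediate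
22 | rac-(4E)-2,4,6-tris[4-(benzyloxy)benzyl]-5-[(benzyloxy)methoxy]-7-[2-(3-methoxyphenyl)ethyl]octa-1,4,7-trien-3-one | C=C(Cc1ccc(OCc2ccccc2)cc1)C(=O)/C(Cc1ccc(OCc2ccccc2)cc1)=C(/OCOCc1ccccc1)C(Cc1ccc(OCc2ccccc2)cc1)C(=C)CCc1cccc(OC)c1 | intermediate
23 | rac-2,4,6-tris[4-(benzyloxy)benzyl]-3-[(benzyloxy)methoxy]-5-[2-(3-methoxyphenyl)ethyl]cyclohexa-2,5-dien-1-one | O=C1C(Cc2ccc(OCc3ccccc3)cc2)=C(OCOCc2ccccc2)C(Cc2ccc(OCc3ccccc3)cc2)C(CCc2cccc(OC)c2)=C1Cc1ccc(OCc2ccccc2)cc1 | intermediate
24 | 2,4,6-tris[4-(benzyloxy)benzyl]-3-[(benzyloxy)methoxy]-5-[2-(3-methoxyphenyl)ethyl]phenol | COc1cccc(CCc2c(Cc3ccc(OCc4ccccc4)cc3)c(OCOCc3ccccc3)c(Cc3ccc(OCc4ccccc4)cc3)c(O)c2Cc2ccc(OCc3ccccc3)cc2)c1 | intermediate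
25 | 1-[(benzyloxy)methoxy]-2,4,6-tris[4-(benzyloxy)benzyl]-3-methoxy-5-[2-(3-methoxyphenyl)ethyl]benzene | COc1cccc(CCc2c(Cc3ccc(OCc4ccccc4)cc3)c(OCOCc3ccccc3)c(Cc3ccc(OCc4ccccc4)cc3)c(OC)c2Cc2ccc(OCc3ccccc3)cc2)c1 | intermediate
26 | 2,4,6-tris(4-hydroxybenzyl)-3-methoxy-5-[2-(3-methoxyphenyl)ethyl]phenol (CNP0285788.0) | COc1cccc(CCc2c(Cc3ccc(O)cc3)c(O)c(Cc3ccc(O)cc3)c(OC)c2Cc2ccc(O)cc2)c1 | target

**Step count and risks**

Total steps: 11. Longest linear sequence: 8 steps (steps 1, 2, 5, 6, 8, 9, 10, 11).

Steps most likely to fail: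

Step 9. A tetrasubstituted ring alkene has to form between a hindered, α-branched 1,1-disubstituted alkene and an electron-poor α-substituted enone, so catalyst decay, alkene migration or dimerisation may outrun ring closure. The fallback leaves the C6 benzyl group out of the ring closure, so that only a trisubstituted ring alkene is needed, and sets out from 15. Addition of CH2=CHMgBr (THF, −20 °C, cold acidic quench) to the N-methoxy-N-methylamide should give rac-(4E)-4,6-bis[4-(benzyloxy)benzyl]-5-[(benzyloxy)methoxy]-7-[2-(3-methoxyphenyl)ethyl]octa-1,4,7-trien-3-one F1. Ring-closing metathesis of this vinyl ketone with the second-generation Grubbs catalyst RuCl2(=CHPh)(PCy3)(1,3-dimesitylimidazolidin-2-ylidene) in toluene, followed by the same tautomerisation, should give 2,4-bis[4-(benzyloxy)benzyl]-3-[(benzyloxy)methoxy]-5-[2-(3-methoxyphenyl)ethyl]phenol F2, whose only free ring position is C6, ortho to the hydroxyl. C-Benzylation of its sodium phenoxide with chloride 5 in toluene (NaH, reflux), conditions that favour ortho C-alkylation of phenoxides, returns to the route at 24.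

Step 6. The enol ether may form with the wrong double-bond geometry (alkoxy group cis to the amide carbonyl, C2 and C5 trans), or alkylation may occur at C4. The fallback drops the enol ether and uses the symmetry of ring A, setting out from 13. Vinyllithium 20 (2.2 equiv; the first equivalent forms the C4 enolate, the second adds to the amide) should give 2,4,6-tris[4-(benzyloxy)benzyl]-7-[2-(3-methoxyphenyl)ethyl]octa-1,7-diene-3,5-dione F3, whose diketo form can rotate freely into the reactive conformation. Ring-closing metathesis under the conditions of step 9 and double tautomerisation should give 2,4,6-tris[4-(benzyloxy)benzyl]-5-[2-(3-methoxyphenyl)ethyl]benzene-1,3-diol F4. Its two hydroxyls are related by the mirror plane through C1 and C4, so mono-methylation (MeI, 1 equiv, K2CO3, acetone; diol recycled, dimethyl ether separated) gives a single compound, 2,4,6-tris[4-(benzyloxy)benzyl]-3-methoxy-5-[2-(3-methoxyphenyl)ethyl]phenol F5. Hydrogenolysis (H2, Pd/C) returns to the route at 26.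

Step 8. The twisted amide carbonyl, flanked by the C4 benzyl group and the branched C2 substituent, may resist attack, so that the basic vinyllithium removes the C2–H instead and the C1 alkene migrates. The fallback passes through the aldehyde oxidation level and sets out from 15. Reduction with i-Bu2AlH (THF, −78 °C) should give rac-(2E)-2,4-bis[4-(benzyloxy)benzyl]-3-[(benzyloxy)methoxy]-7-(3-methoxyphenyl)-5-methylidenehept-2-enal F6. Addition of vinyllithium 20 at −78 °C to this far more electrophilic and less hindered carbonyl should give (4E)-2,4,6-tris[4-(benzyloxy)benzyl]-5-[(benzyloxy)methoxy]-7-[2-(3-methoxyphenyl)ethyl]octa-1,4,7-trien-3-ol F7 as a mixture of diastereomers. Oxidation with Dess–Martin periodinane buffered with NaHCO3 (CH2Cl2, 0 °C) returns to the route at 22.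

**Further compounds**

F1 | step 9 | rac-(4E)-4,6-bis[4-(benzyloxy)benzyl]-5-[(benzyloxy)methoxy]-7-[2-(3-methoxyphenyl)ethyl]octa-1,4,7-trien-3-one | C=CC(=O)/C(Cc1ccc(OCc2ccccc2)cc1)=C(/OCOCc1ccccc1)C(Cc1ccc(OCc2ccccc2)cc1)C(=C)CCc1cccc(OC)c1
F2 | step 9 | 2,4-bis[4-(benzyloxy)benzyl]-3-[(benzyloxy)methoxy]-5-[2-(3-methoxyphenyl)ethyl]phenol | COc1cccc(CCc2cc(O)c(Cc3ccc(OCc4ccccc4)cc3)c(OCOCc3ccccc3)c2Cc2ccc(OCc3ccccc3)cc2)c1
F3 | step 6 | 2,4,6-tris[4-(benzyloxy)benzyl]-7-[2-(3-methoxyphenyl)ethyl]octa-1,7-diene-3,5-dione | C=C(Cc1ccc(OCc2ccccc2)cc1)C(=O)C(Cc1ccc(OCc2ccccc2)cc1)C(=O)C(Cc1ccc(OCc2ccccc2)cc1)C(=C)CCc1cccc(OC)c1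
F4 | step 6 | 2,4,6-tris[4-(benzyloxy)benzyl]-5-[2-(3-methoxyphenyl)ethyl]benzene-1,3-diol | COc1cccc(CCc2c(Cc3ccc(OCc4ccccc4)cc3)c(O)c(Cc3ccc(OCc4ccccc4)cc3)c(O)c2Cc2ccc(OCc3ccccc3)cc2)c1
F5 | step 6 | 2,4,6-tris[4-(benzyloxy)benzyl]-3-methoxy-5-[2-(3-methoxyphenyl)ethyl]phenol | COc1cccc(CCc2c(Cc3ccc(OCc4ccccc4)cc3)c(O)c(Cc3ccc(OCc4ccccc4)cc3)c(OC)c2Cc2ccc(OCc3ccccc3)cc2)c1
F6 | step 8 | rac-(2E)-2,4-bis[4-(benzyloxy)benzyl]-3-[(benzyloxy)methoxy]-7-(3-methoxyphenyl)-5-methylidenehept-2-enal | O=C/C(Cc1ccc(OCc2ccccc2)cc1)=C(/OCOCc1ccccc1)C(Cc1ccc(OCc2ccccc2)cc1)C(=C)CCc1cccc(OC)c1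
F7 | step 8 | (4E)-2,4,6-tris[4-(benzyloxy)benzyl]-5-[(benzyloxy)methoxy]-7-[2-(3-methoxyphenyl)ethyl]octa-1,4,7-trien-3-ol (mixture of diastereomers) | C=C(Cc1ccc(OCc2ccccc2)cc1)C(O)/C(Cc1ccc(OCc2ccccc2)cc1)=C(/OCOCc1ccccc1)C(Cc1ccc(OCc2ccccc2)cc1)C(=C)CCc1cccc(OC)c1
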